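The seven-membered ring (C1, C5–C10; daucane numbering) is treated as a cyclohepta-1,4-diene: C8=C9 is already there and the C6 carbinol is taken back to an enol silane C5=C6. That ring is cut at C7–C8 and C1–C10 into a cyclopentenyl siloxy diene (C7=C6–C5=C1, with C4 from (S)-terpinen-4-ol) and a vinylcarbenoid (C8–C9=C10–O). In one operation, rhodium-carbenoid cyclopropanation of C6=C7 and Cope rearrangement of the resulting cis-divinylcyclopropane close the ring, create quaternary C1 and oxygenated C10 with their trans relation, and leave C6 as an enol ether and C14 as an ester for later adjustment.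

Key step: step 8

Remark (numbering, abbreviations): daucane numbering is used for all bicyclic compounds (C1 quaternary ring-fusion carbon bearing methyl C15; C2, C3 CH2; C4 carbinol bearing isopropyl; C5 ring-fusion CH; C6–C10 in the seven-membered ring; C14 on C8); β is the face of the C15 methyl; TES = triethylsilyl, TBS = tert-butyldimethylsilyl.

Assumption: the sense of induction of Rh2(DOSP)4 is taken to be the one it shows in cyclopropanations of styrene by aryl- and vinyldiazoacetates, which points to the S-configured catalyst here; should the sense be opposite, the R-configured catalyst takes its place.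

Design changes relative to the simplest version of this disconnection:
- The C10 oxygen is carried as a TBS ether, not an acetate, because an acetate would not survive reduction of the C14 ester.
- The vinyldiazoacetate is made by diazo aldol addition and dehydration, which should give the E alkene that the Cope step needs, whereas enol acetylation of an aldehyde gives E/Z mixtures.
- The C4 alcohol is silylated first, so that the β-oxygenated aldehyde cannot undergo retro-aldol cleavage.
- Both the C4 ether and the enol ether are TES groups, so one fluoride step frees the ketone and the C4 hydroxyl while the C10 TBS ether stays.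

Step 1
Reactants: 1 (S)-terpinen-4-ol
Product: 2 triethyl{[(1S)-4-methyl-1-(propan-2-yl)cyclohex-3-en-1-yl]oxy}silane
Conditions: Et3SiOTf, 2,6-lutidine, CH2Cl2, 0 °C
Reagents that add atoms: triethylsilyl trifluoromethanesulfonate, CC[Si](CC)(CC)OS(=O)(=O)C(F)(F)F
Why: A silyl triflate with a hindered pyridine base silylates even this tertiary alcohol (O-silylation); the ether later prevents retro-aldol cleavage of the β-oxygenated aldehyde and O–H insertion of the carbenoid, and the carbinol stereocentre is not touched.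

Step 2
Reactants: 2 triethyl{[(1S)-4-methyl-1-(propan-2-yl)cyclohex-3-en-1-yl]oxy}silane
Product: 5 (5R)-2-methyl-5-(propan-2-yl)-5-(triethylsilyloxy)cyclopent-1-ene-1-carbaldehyde, via ozonide 3 (not isolated), via keto aldehyde 4 (not isolated)
Conditions: O3, CH2Cl2, −78 °C; PPh3, −78 °C to rt; then piperidine, AcOH, 40 °C
Reagents that add atoms: ozone, [O-][O+]=O
Why: Ozonolysis cleaves the only C=C to keto aldehyde 4 after reduction of ozonide 3, and the piperidine enamine of the aldehyde then adds to the methyl ketone and dehydrates (intramolecular aldol condensation closing the five-membered ring) to the tetrasubstituted enal, the aldehyde being the nucleophile because only it forms the enamine readily; no stereocentre is formed and C4 is retained.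

Step 3
Reactants: 5 (5R)-2-methyl-5-(propan-2-yl)-5-(triethylsilyloxy)cyclopent-1-ene-1-carbaldehyde
Product: 6 1-[(5R)-2-methyl-5-(propan-2-yl)-5-(triethylsilyloxy)cyclopent-1-en-1-yl]ethan-1-ol (both carbinol epimers)
Conditions: MeMgBr, THF, −78 to 0 °C; aq. NH4Cl
Reagents that add atoms: methylmagnesium bromide, C[Mg]Br
Why: Grignard 1,2-addition to the β,β-disubstituted enal, where conjugate addition is blocked; the new carbinol centre is removed in step 4, so its configuration is irrelevant.

Step 4
Reactants: 6 1-[(5R)-2-methyl-5-(propan-2-yl)-5-(triethylsilyloxy)cyclopent-1-en-1-yl]ethan-1-ol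
Product: 7 1-[(5R)-2-methyl-5-(propan-2-yl)-5-(triethylsilyloxy)cyclopent-1-en-1-yl]ethan-1-one
Conditions: Dess–Martin periodinane, CH2Cl2, 0 °C to rt
Reagents that add atoms: none
Why: Dess–Martin oxidation of a secondary allylic alcohol to the enone under near-neutral conditions that leave the tertiary silyl ether intact.

Step 5
Reactants: 7 1-[(5R)-2-methyl-5-(propan-2-yl)-5-(triethylsilyloxy)cyclopent-1-en-1-yl]ethan-1-one
Product: 8 (5R)-2-methyl-5-(propan-2-yl)-5-(triethylsilyloxy)-1-[1-(triethylsilyloxy)ethenyl]cyclopent-1-ene (siloxy diene C7=C6–C5=C1)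
Conditions: Et3SiOTf, Et3N, CH2Cl2, −78 to 0 °C
Reagents that add atoms: triethylsilyl trifluoromethanesulfonate, CC[Si](CC)(CC)OS(=O)(=O)C(F)(F)F
Why: Soft enolisation (silyl triflate and amine) of the methyl ketone on its methyl group gives the cross-conjugated 2-siloxy diene, the usual outcome for methyl enones, and no stereocentre is formed.

Step 6
Reactants: 9 ethyl diazoacetate; 10 (tert-butyldimethylsilyloxy)acetaldehyde
Product: 11 ethyl 4-(tert-butyldimethylsilyloxy)-2-diazo-3-hydroxybutanoate (racemic)
Conditions: DBU (10 mol %), MeCN, 0 °C to rt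
Reagents that add atoms: none
Why: Amidine-catalysed aldol-type addition of the diazoacetate carbon to the aldehyde (diazo aldol reaction); the carbinol centre is racemic and is destroyed in step 7.

Step 7
Reactants: 11 ethyl 4-(tert-butyldimethylsilyloxy)-2-diazo-3-hydroxybutanoate
Product: 12 ethyl (3E)-4-(tert-butyldimethylsilyloxy)-2-diazobut-3-enoate
Conditions: POCl3, Et3N, CH2Cl2, 0 °C; used at once
Reagents that add atoms: none
Why: Dehydration of a β-hydroxy α-diazo ester through its dichlorophosphate (E2-type elimination) gives the vinyldiazoacetate, the E alkene being expected because the siloxy group lies anti to the diazo ester carbon in the elimination; 12 is used promptly because such diazo dienes slowly close to pyrazoles.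

Step 8
Reactants: 8 siloxy diene; 12 ethyl (3E)-4-(tert-butyldimethylsilyloxy)-2-diazobut-3-enoate
Product: 14 ethyl (1S,4R,10R)-10-(tert-butyldimethylsilyloxy)-4,6-bis(triethylsilyloxy)dauca-5,8-dien-14-oate, via cis-divinylcyclopropane 13 (not isolated)
Conditions: Rh2(S-DOSP)4 [dirhodium tetrakis((S)-N-(4-dodecylbenzenesulfonyl)prolinate), 1 mol %], hexanes, slow addition of 12, −78 °C to rt; then 60 °C
Reagents that add atoms: none
Why: The diazo ester loses N2 on the dirhodium catalyst to a donor/acceptor vinylcarbenoid whose carbene carbon C8 adds to C6=C7 of 8 (a [2+1] closure of the temporary three-membered ring C6–C7–C8) with the cyclopentenyl group cis to the carbenoid vinyl group, as is usual for donor/acceptor carbenoids, giving cis-divinylcyclopropane 13. The push–pull C6–C8 bond (siloxy donor, ester acceptor) then breaks in a boat [3,3]-sigmatropic (Cope) shift that closes the seven-membered ring by forming C1–C10 and leaves C5=C6 as the enol silane and C8=C9 as the enoate; the closest known reaction type is the tandem cyclopropanation/Cope rearrangement (formal (4+3) cycloaddition) of vinyldiazoacetates with 2-siloxy dienes. In the boat the E substituents of the two vinyl termini (the siloxy group on C10 and ring carbon C2 on C1) point outward and end cis, so the C10 oxygen is trans to the C15 methyl, as in the target. The absolute configuration of C1 and C10 follows from the face of C6=C7 that is cyclopropanated, which the chiral prolinate catalyst is expected to dictate and which must place the new C1–C10 bond anti to the C4 siloxy group. The step needs site selectivity for the terminal, oxygen-activated C6=C7 over the tetrasubstituted C5=C1 (secured by sterics and the donor oxygen), cis-divinyl diastereoselectivity, and suppression of attack at the vinylogous carbon C10, which the E-siloxy substituent and the hydrocarbon solvent favour.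

Step 9
Reactants: 14 ethyl (1S,4R,10R)-10-(tert-butyldimethylsilyloxy)-4,6-bis(triethylsilyloxy)dauca-5,8-dien-14-oate
Product: 15 (1S,4R,10R)-10-(tert-butyldimethylsilyloxy)-4,6-bis(triethylsilyloxy)dauca-5,8-dien-14-ol
Conditions: iBu2AlH, CH2Cl2, −78 °C; aq. KNaC4H4O6
Reagents that add atoms: none
Why: 1,2-Reduction of the α,β-unsaturated ester to the allylic alcohol by a dialkylaluminium hydride at low temperature; silyl ethers and the enol silane are inert and no stereocentre changes.

Step 10
Reactants: 15 (1S,4R,10R)-10-(tert-butyldimethylsilyloxy)-4,6-bis(triethylsilyloxy)dauca-5,8-dien-14-ol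
Product: 17 (1S,4R,10R)-10-(tert-butyldimethylsilyloxy)-4,6-bis(triethylsilyloxy)dauca-5,8-diene, via allylic mesylate 16 (not isolated)
Conditions: MsCl, Et3N, THF, −40 °C; then LiEt3BH, −40 to 0 °C
Reagents that add atoms: none
Why: The primary allylic alcohol is activated as its mesylate and displaced by hydride (SN2 at the unhindered CH2; the SN2′ position C9 is shielded by the neopentylic, oxygen-bearing C10), which turns C14 into the C8 methyl group.

Step 11
Reactants: 17 (1S,4R,10R)-10-(tert-butyldimethylsilyloxy)-4,6-bis(triethylsilyloxy)dauca-5,8-diene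
Product: 18 (1S,4R,5R,10R)-10-(tert-butyldimethylsilyloxy)-4-hydroxydauc-8-en-6-one (trans ring fusion, H5 on the α face)
Conditions: HF·pyridine, pyridine, THF, 0 °C
Reagents that add atoms: none
Why: Buffered fluoride should cleave the enol silane first and the hindered tertiary TES ether second while the neopentylic secondary TBS ether survives (selective desilylation); C5 is protonated on the α face, anti to the C15 methyl and the still-silylated C4 oxygen, and the resulting trans-fused ketone is also the expected thermodynamic epimer (C6 cis to the small C4 oxygen and not to isopropyl, held by an O–H···O=C bond).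

Step 12
Reactants: 18 (1S,4R,5R,10R)-10-(tert-butyldimethylsilyloxy)-4-hydroxydauc-8-en-6-one
Product: 19 (1S,4R,5S,6S,10R)-10-(tert-butyldimethylsilyloxy)dauc-8-ene-4,6-diol
Conditions: Me4NBH(OAc)3, MeCN/AcOH, −20 °C
Reagents that add atoms: none
Why: Hydroxyl-directed reduction of a β-hydroxy ketone (Evans–Saksena reduction): the acetoxyborohydride bound to the C4 hydroxyl delivers hydride intramolecularly to the C6 face syn to O4, which sets C6 with its hydroxyl on the α face, anti to the C4 hydroxyl; the reagent touches neither the alkene nor the silyl ether.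

Step 13
Reactants: 19 (1S,4R,5S,6S,10R)-10-(tert-butyldimethylsilyloxy)dauc-8-ene-4,6-diol
Product: 20 (1S,4R,5S,6S,10R)-6-benzoyloxy-10-(tert-butyldimethylsilyloxy)dauc-8-en-4-ol
Conditions: BzCl, DMAP, Et3N, CH2Cl2, 0 °C to rt
Reagents that add atoms: benzoyl chloride, O=C(Cl)c1ccccc1
Why: Nucleophile-catalysed acylation (DMAP) takes place only at the secondary C6 hydroxyl; the hindered tertiary C4 hydroxyl does not react and C6 keeps its configuration.

Step 14
Reactants: 20 (1S,4R,5S,6S,10R)-6-benzoyloxy-10-(tert-butyldimethylsilyloxy)dauc-8-en-4-ol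
Product: 21 (1S,4R,5S,6S,10R)-6-benzoyloxydauc-8-ene-4,10-diol
Conditions: HF·pyridine, THF, 0 °C to rt
Reagents that add atoms: none
Why: Desilylation of the remaining secondary silyl ether by unbuffered HF·pyridine under non-basic conditions, which avoids benzoate migration between the C6 and C10 oxygens.

Step 15
Reactants: 21 (1S,4R,5S,6S,10R)-6-benzoyloxydauc-8-ene-4,10-diol
Product: 22 (1S,4R,5S,6S,10R)-10-angeloyloxy-6-benzoyloxydauc-8-en-4-ol (CNP0397959.1)
Conditions: angelic acid, 2,4,6-trichlorobenzoyl chloride, Et3N, toluene, rt; then 21, 80 °C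
Reagents that add atoms: angelic acid ((Z)-2-methylbut-2-enoic acid), C/C=C(/C)C(=O)O
Why: Yamaguchi esterification through the mixed anhydride of angelic acid acylates the secondary allylic C10 hydroxyl (the tertiary C4 hydroxyl is inert), a protocol chosen because it transfers the angeloyl group without Z to E isomerisation to the tiglate; C10 reacts at oxygen and keeps its configuration.

Compound list
1 | (S)-terpinen-4-ol, (1S)-4-methyl-1-(propan-2-yl)cyclohex-3-en-1-ol | CC1=CC[C@](O)(C(C)C)CC1 | starting material
2 | triethyl{[(1S)-4-methyl-1-(propan-2-yl)cyclohex-3-en-1-yl]oxy}silane | CC1=CC[C@](O[Si](CC)(CC)CC)(C(C)C)CC1 | intermediate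
3 | ozonide (1,2,4-trioxolane) of 2 across the former C=C, silyloxy carbon unchanged, ozonide carbons as formed | CC12CC[C@@](O[Si](CC)(CC)CC)(C(C)C)CC(OO1)O2 | intermediate
4 | (3S)-6-oxo-3-(propan-2-yl)-3-(triethylsilyloxy)heptanal | O=CC[C@](O[Si](CC)(CC)CC)(C(C)C)CCC(C)=O | intermediate
5 | (5R)-2-methyl-5-(propan-2-yl)-5-(triethylsilyloxy)cyclopent-1-ene-1-carbaldehyde | O=CC1=C(C)CC[C@@]1(O[Si](CC)(CC)CC)C(C)C | intermediate
6 | 1-[(5R)-2-methyl-5-(propan-2-yl)-5-(triethylsilyloxy)cyclopent-1-en-1-yl]ethan-1-ol, both carbinol epimers | CC(O)C1=C(C)CC[C@@]1(O[Si](CC)(CC)CC)C(C)C | intermediate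
7 | 1-[(5R)-2-methyl-5-(propan-2-yl)-5-(triethylsilyloxy)cyclopent-1-en-1-yl]ethan-1-one | CC(=O)C1=C(C)CC[C@@]1(O[Si](CC)(CC)CC)C(C)C | intermediate
8 | (5R)-2-methyl-5-(propan-2-yl)-5-(triethylsilyloxy)-1-[1-(triethylsilyloxy)ethenyl]cyclopent-1-ene | C=C(O[Si](CC)(CC)CC)C1=C(C)CC[C@@]1(O[Si](CC)(CC)CC)C(C)C | intermediate
9 | ethyl diazoacetate | CCOC(=O)C=[N+]=[N-] | starting material
10 | (tert-butyldimethylsilyloxy)acetaldehyde | O=CCO[Si](C)(C)C(C)(C)C | starting material
11 | ethyl 4-(tert-butyldimethylsilyloxy)-2-diazo-3-hydroxybutanoate, racemic | CCOC(=O)C(=[N+]=[N-])C(O)CO[Si](C)(C)C(C)(C)C | intermediate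
12 | ethyl (3E)-4-(tert-butyldimethylsilyloxy)-2-diazobut-3-enoate | CCOC(=O)C(=[N+]=[N-])/C=C/O[Si](C)(C)C(C)(C)C | intermediate
13 | ethyl (1S,2R)-1-[(E)-2-(tert-butyldimethylsilyloxy)ethenyl]-2-[(5R)-2-methyl-5-(propan-2-yl)-5-(triethylsilyloxy)cyclopent-1-en-1-yl]-2-(triethylsilyloxy)cyclopropane-1-carboxylate, ethenyl and cyclopentenyl groups cis | CCOC(=O)[C@]1(/C=C/O[Si](C)(C)C(C)(C)C)C[C@@]1(O[Si](CC)(CC)CC)C2=C(C)CC[C@@]2(O[Si](CC)(CC)CC)C(C)C | intermediate
14 | ethyl (1S,4R,10R)-10-(tert-butyldimethylsilyloxy)-4,6-bis(triethylsilyloxy)dauca-5,8-dien-14-oate | CC(C)(C)[Si](C)(C)O[C@@H]1C=C(C(=O)OCC)CC(O[Si](CC)(CC)CC)=C2[C@]1(C)CC[C@@]2(O[Si](CC)(CC)CC)C(C)C | intermediate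
15 | (1S,4R,10R)-10-(tert-butyldimethylsilyloxy)-4,6-bis(triethylsilyloxy)dauca-5,8-dien-14-ol | CC(C)(C)[Si](C)(C)O[C@@H]1C=C(CO)CC(O[Si](CC)(CC)CC)=C2[C@]1(C)CC[C@@]2(O[Si](CC)(CC)CC)C(C)C | intermediate
16 | 14-methanesulfonate of 15 | CC(C)(C)[Si](C)(C)O[C@@H]1C=C(COS(C)(=O)=O)CC(O[Si](CC)(CC)CC)=C2[C@]1(C)CC[C@@]2(O[Si](CC)(CC)CC)C(C)C | intermediate
17 | (1S,4R,10R)-10-(tert-butyldimethylsilyloxy)-4,6-bis(triethylsilyloxy)dauca-5,8-diene | CC(C)(C)[Si](C)(C)O[C@@H]1C=C(C)CC(O[Si](CC)(CC)CC)=C2[C@]1(C)CC[C@@]2(O[Si](CC)(CC)CC)C(C)C | intermediate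
18 | (1S,4R,5R,10R)-10-(tert-butyldimethylsilyloxy)-4-hydroxydauc-8-en-6-one, trans-fused | CC(C)(C)[Si](C)(C)O[C@@H]1C=C(C)CC(=O)[C@@H]2[C@]1(C)CC[C@@]2(O)C(C)C | intermediate
19 | (1S,4R,5S,6S,10R)-10-(tert-butyldimethylsilyloxy)dauc-8-ene-4,6-diol | CC(C)(C)[Si](C)(C)O[C@@H]1C=C(C)C[C@H](O)[C@@H]2[C@]1(C)CC[C@@]2(O)C(C)C | intermediate
20 | (1S,4R,5S,6S,10R)-6-benzoyloxy-10-(tert-butyldimethylsilyloxy)dauc-8-en-4-ol | CC(C)(C)[Si](C)(C)O[C@@H]1C=C(C)C[C@H](OC(=O)c2ccccc2)[C@@H]2[C@]1(C)CC[C@@]2(O)C(C)C | intermediate
21 | (1S,4R,5S,6S,10R)-6-benzoyloxydauc-8-ene-4,10-diol | O[C@@H]1C=C(C)C[C@H](OC(=O)c2ccccc2)[C@@H]2[C@]1(C)CC[C@@]2(O)C(C)C | intermediate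
22 | (1S,4R,5S,6S,10R)-10-angeloyloxy-6-benzoyloxydauc-8-en-4-ol, CNP0397959.1 | C/C=C(/C)C(=O)O[C@@H]1C=C(C)C[C@H](OC(=O)c2ccccc2)[C@@H]2[C@]1(C)CC[C@@]2(O)C(C)C | target

Total step count: 15.
Longest linear sequence: 13 steps (steps 1–5 and 8–15, from 1); the diazo partner needs 2 steps (6 and 7).

Steps most likely to fail

Step 8. The carbenoid is strongly stabilised by the siloxy donor on C10. It may therefore be attacked at C10 instead of C8, or be lost to carbenoid dimerisation and pyrazole formation before it reaches the hindered C6=C7. The facial preference of the catalyst may also be opposed by the C4 centre, which would show as the C1/C10 diastereomer and would first be probed with the enantiomeric catalyst. The fallback sets out from 8 and comes back at 17, and replaces the siloxy carbenoid by the less donating acetoxy one. Methyl 4-oxobutanoate is enol-acetylated (Ac2O, Et3N, DMAP) to methyl (E)-4-acetoxybut-3-enoate F1, which is separated from methyl (Z)-4-acetoxybut-3-enoate F2. Diazo transfer (4-acetamidobenzenesulfonyl azide, DBU, MeCN, 0 °C) gives methyl (E)-4-acetoxy-2-diazobut-3-enoate F3. With 8 under the same dirhodium catalysis this should pass through the acetoxy cis-divinylcyclopropane F4 to the C10 acetate cycloheptadiene ester F5. iBu2AlH cleaves both esters to the 10,14-diol F6. Selective mesylation of the primary allylic hydroxyl gives the 14-monomesylate F7, and LiEt3BH gives the C10 alcohol F8. Silylation with tBuMe2SiOTf and 2,6-lutidine then returns to 17.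

Step 11. Protonation of C5 may occur from the β face and give the cis-fused ketone, and the free β-hydroxy ketone may lose water or let C8=C9 move into conjugation. The fallback sets out from 17 and comes back at 18, and relies on thermodynamic instead of kinetic control while C4 stays silylated. Methanolysis (K2CO3, MeOH, 0 °C) cleaves only the enol silane and gives the trans-fused C4-silylated ketone F9 together with its C5 epimer F10. A trace of DBU in toluene equilibrates F10 into F9 through the C5 enolate; the siloxy groups at C4 and C10 are poor leaving groups. HF·pyridine then removes the C4 silyl group and gives 18.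

Step 12. External hydride attack on the α face of the ketone, anti to the C15 methyl, may outrun the directed delivery and give the 6β alcohol. The fallback sets out from 18 and comes back at 20, and turns that preference to use. NaBH4 in MeOH at −40 °C gives the 6β alcohol F11 on purpose. Mitsunobu esterification with benzoic acid (PPh3, diisopropyl azodicarboxylate, toluene) then inverts C6 and gives benzoate 20 directly.

Further compounds
F1 | step 8 | methyl (E)-4-acetoxybut-3-enoate | COC(=O)C/C=C/OC(C)=O
F2 | step 8 | methyl (Z)-4-acetoxybut-3-enoate | COC(=O)C/C=C\OC(C)=O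
F3 | step 8 | methyl (E)-4-acetoxy-2-diazobut-3-enoate | COC(=O)C(=[N+]=[N-])/C=C/OC(C)=O
F4 | step 8 | methyl (1S,2R)-1-[(E)-2-acetoxyethenyl]-2-[(5R)-2-methyl-5-(propan-2-yl)-5-(triethylsilyloxy)cyclopent-1-en-1-yl]-2-(triethylsilyloxy)cyclopropane-1-carboxylate | COC(=O)[C@]1(/C=C/OC(C)=O)C[C@@]1(O[Si](CC)(CC)CC)C2=C(C)CC[C@@]2(O[Si](CC)(CC)CC)C(C)C
F5 | step 8 | methyl (1S,4R,10R)-10-acetoxy-4,6-bis(triethylsilyloxy)dauca-5,8-dien-14-oate | CC(=O)O[C@@H]1C=C(C(=O)OC)CC(O[Si](CC)(CC)CC)=C2[C@]1(C)CC[C@@]2(O[Si](CC)(CC)CC)C(C)C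
F6 | step 8 | (1S,4R,10R)-4,6-bis(triethylsilyloxy)dauca-5,8-diene-10,14-diol | O[C@@H]1C=C(CO)CC(O[Si](CC)(CC)CC)=C2[C@]1(C)CC[C@@]2(O[Si](CC)(CC)CC)C(C)C
F7 | step 8 | 14-methanesulfonate of F6 | O[C@@H]1C=C(COS(C)(=O)=O)CC(O[Si](CC)(CC)CC)=C2[C@]1(C)CC[C@@]2(O[Si](CC)(CC)CC)C(C)C
F8 | step 8 | (1S,4R,10R)-4,6-bis(triethylsilyloxy)dauca-5,8-dien-10-ol | O[C@@H]1C=C(C)CC(O[Si](CC)(CC)CC)=C2[C@]1(C)CC[C@@]2(O[Si](CC)(CC)CC)C(C)C
F9 | step 11 | trans-fused 10-(tert-butyldimethylsilyloxy)-4-(triethylsilyloxy)dauc-8-en-6-one, H5 on the α face | CC(C)(C)[Si](C)(C)O[C@@H]1C=C(C)CC(=O)[C@@H]2[C@]1(C)CC[C@@]2(O[Si](CC)(CC)CC)C(C)C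
F10 | step 11 | C5 epimer of F9, cis-fused | CC(C)(C)[Si](C)(C)O[C@@H]1C=C(C)CC(=O)[C@H]2[C@]1(C)CC[C@@]2(O[Si](CC)(CC)CC)C(C)C
F11 | step 12 | C6 epimer of 19, 6β-hydroxyl | CC(C)(C)[Si](C)(C)O[C@@H]1C=C(C)C[C@@H](O)[C@@H]2[C@]1(C)CC[C@@]2(O)C(C)C
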